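- I have no rate constants for this flask, but I have 3 runs, and I divide G gained by Q lost so that I can hold them side by side.
- Time stays in this ratio: Wednesday's run reads 0.175 at 4.00 min and 0.256 at 8.00 min, a rise, so I use it as a reading tied to its moment.

| setting | Thursday's | Wednesday's | Tuesday's | north-east | north-west | north | west |
|---|---|---|---|---|---|---|---|
| Q | 0.26 M | 1 M | 0.51 M | 0.51 M | 0.51 M | 0.51 M | 0.51 M |
| Z | 0.1 mol% | 0.1 mol% | 0.2 mol% | 0.1 mol% | 0.1 mol% | 0.1 mol% | 0.1 mol% |
| temperature | −19 °C | 6 °C | −19 °C | 15 °C | −30 °C | −15 °C | 0 °C |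
| remark | run made earlier | run made earlier | run made earlier |  |  |  |  |
| time |  |  |  | 20 min | 20 min | 20 min | 20 min |

| run | time / min | G / % | Q / % |
|---|---|---|---|
| Thursday's | 15.0 | 1 | 91 |
| Thursday's | 25.0 | 2 | 82 |
| Thursday's | 30.0 | 1 | 79 |
| Thursday's | 50.0 | 9 | 66 |
| Thursday's | 60.0 | 6 | 60 |
| Thursday's | 80.0 | 11 | 53 |
| Wednesday's | 4.00 | 10 | 43 |
| Wednesday's | 8.00 | 20 | 22 |
| Wednesday's | 10.0 | 21 | 16 |
| Wednesday's | 15.0 | 29 | 13 |
| Wednesday's | 20.0 | 32 | 14 |
| Wednesday's | 25.0 | 41 | 11 |
| Tuesday's | 8.00 | 0 | 93 |
| Tuesday's | 15.0 | 5 | 86 |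
| Tuesday's | 25.0 | 7 | 72 |
| Tuesday's | 40.0 | 10 | 61 |
| Tuesday's | 80.0 | 20 | 30 |

(each reading ± 2 percentage points)

- which flask leads in amount of G, in percent of the Q charged ("all alike" within 1.5 percentage points) (north-east / north-west / north / west / all alike)
- how much G is there at the end, in percent of the Q charged: north-east
- how much G is there at the end, in percent of the Q charged: north-west
- how much G is there at the end, in percent of the Q charged: north
- how much G is there at the end, in percent of the Q charged: west

- the analysis behind the earlier runs scatters by 2 percentage points, standard deviation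

- Thursday's run, at −19 °C and [Q] of 0.26 M, reads 0.234 of G per Q lost at its last reading, and Tuesday's, with 0.2 mol% of Z, reads 0.286 at its last.
- Wednesday's run is my second way to that number: at 6 °C and [Q] of 1 M it reads 0.256 at 8.00 min, and its gap to Thursday's is smaller than what the scatter of 2 percentage points in G moves this ratio, so I trust the agreement at these readings.
- I carry the mean of these 3 readings, 0.259, as the G share, the selectivity for G on Q lost, which is about a quarter; it is an estimate from these moments, with no claim to hold at every time.
- The two ways part at Wednesday's last reading, where G per Q lost stands at 0.461.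
- That reading cheats: from 10.0 min to 25.0 min, G gains 20 points while Q loses 5 points, a step ratio of 4.00, above one, so this G comes from an unseen store, and 63.0% of the charge is neither Q nor G at 10.0 min.
- For Q lost, I treat the fall as pseudo-first-order, with 0.00794 min⁻¹ from Thursday's run and 0.211 min⁻¹ from Wednesday's, and I draw ln k straight in temperature, although [Q] changes between those runs too.
- In west, this loses 85.3% of Q in 20 min, so I expect 22.1% of G.
- The same reckoning gives 6.09% in north and 0.952% in north-west.
- For north-east, I extrapolate past Wednesday's temperature to a Q loss of >99.9%, which gives 25.9% of G plus whatever the store adds, so north-east leads west.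
- The forecast also names north-east, with 50% there, above my figure, and 1% in north-west, 6% in north and 23% in west, its pool being one that “slowly feeds G”.
- The flasks give 31.3% of G in north-east, 0.0511% in north-west, 2.25% in north and 21.2% in west, so north-east leads.

    Q ⇌ L (K = 2.40, k = 0.00100 s⁻¹, Ea = 78.0 kJ mol⁻¹, ΔH = −45.0 kJ mol⁻¹)
    Z ⇌ J (K = 0.110, k = 4.60 × 10⁻⁴ s⁻¹, Ea = 82.0 kJ mol⁻¹, ΔH = −38.0 kJ mol⁻¹)
    Q + J → X (k = 14.0 M⁻¹ s⁻¹, Ea = 43.0 kJ mol⁻¹)
    2 Q → E (k = 5.80 × 10⁻⁴ M⁻¹ s⁻¹, Ea = 51.0 kJ mol⁻¹)
    X → J + G (k = 3.50 s⁻¹, Ea = 56.0 kJ mol⁻¹)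
    (constants at 0 °C)

- West has 19% of its Q left, so its G share is 0.262 against my 0.259, while north-east, with 20% of its Q left, stands at 0.391 and north, with 70% left, at 0.0750. The neighbouring flask is north-west run at −5 °C, with the amounts and the time held. It has 33% of its Q left, so the share reckons 17.4% of G, and the flask holds 14.1%.

(The earlier runs and the new flask were computed with constants of no real substance, noise included.)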